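**Retrosynthetic overview**
1. Feature: in the seven-membered ring C1–C2–C3–C4–C5–C6–C11, the C1 oxygen sits between quaternary C11 and methylene C2. C3 and C6 follow on either side, and C4 carries a methyl group. This is the imprint of a C11–C1–C2 oxyallyl cation added across C2/C5 of 3-methylfuran (bonds C2–C3 and C6–C11), with the furan oxygen bridging C3 and C6.
2. The angelates come off last, with the primary OH kept silylated. The trans C1/C3 diol goes back to a C1,C3-diketone, reduced by a hydroxyl relay C11–CH2OH → C1 → C3. The C10 methyl goes back to a cuprate addition on the C8 enone.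
3. The cyclobutane C4–C5–C6–C7 is cut at C6–C7. The C8-ketone enolate displaces a C6 mesylate whose oxygen is the former furan oxygen, freed by β-elimination from the C1 ketone and never oxidised.
4. The cyclohexanone C4–C5–C10–C9–C8–C7 is cut at C5–C10 (1,6-cuprate addition to the dienone, anti to C6–OSi) and at C4–C7 (oxidative enol silane coupling).
5. Ring order: seven-membered (step 3), six-membered (steps 7–10), four-membered (step 16). The racemic adduct is resolved at the C6 alcohol (step 5).

Key step: step 3

Numbering: C1–C6 and C11 as above. C7 is the cyclobutane CH next to the ketone, C8 the ketone, C9 the CH2 and C10 the CHMe. β is the face of the seven-membered ring that carries the C11 methyl; α is the face that carries C11–CH2O. Target: C1–O β, C3–O α, C4–Me β, C5–H β, C6–H β, with C7 and C10 on α; (1R,3R,4R,5S,6S,7R,10R,11S).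

Design remark: C6 is kept at the alcohol level throughout. A cycloheptadienedione/Diels–Alder annulation was set aside for three reasons:
- the less substituted C2=C3 bond would be the better dienophile;
- the two carbonyl groups pull in opposite regiochemical senses at C4=C5;
- hydride reduction of a C6 ketone in the cis-fused product would come from the convex β face and give the α-alcohol, which C7 cannot displace.

Assumption 1: the empirical size rule for lipase acylation of secondary alcohols holds, so the (6S)-alcohol is the slow-reacting enantiomer. If the preference is reversed, the ester fraction is carried on after enzymatic alcoholysis.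

Assumption 2: compound 20 is drawn as the C3 enol ether. The C1 enol ether regioisomer, if formed, behaves alike and converges in step 19.

**Step 1**
Reactants: 1 4-hydroxy-3-methylbutan-2-one; 2 benzyl 2,2,2-trichloroacetimidate
Product: 3 4-(benzyloxy)-3-methylbutan-2-one (racemic)
Conditions: 2 (1.2 equiv), CF3SO3H (5 mol %), CH2Cl2/cyclohexane, 0 °C to rt
Reagents that add atoms: benzyl 2,2,2-trichloroacetimidate (2), N=C(OCc1ccccc1)C(Cl)(Cl)Cl
Why: Acid-catalysed imidate O-benzylation avoids the base that would cause retro-aldol cleavage or dehydration of the β-hydroxy ketone.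

**Step 2**
Reactants: 3 4-(benzyloxy)-3-methylbutan-2-one
Product: 4 4-(benzyloxy)-3-chloro-3-methylbutan-2-one (racemic)
Conditions: SO2Cl2 (1.05 equiv), CH2Cl2, 0 °C to rt, dark
Reagents that add atoms: sulfuryl chloride, O=S(=O)(Cl)Cl
Why: Ionic α-chlorination of a ketone with SO2Cl2 runs through the more substituted enol, so chlorine enters at the tertiary carbon (future C11), after which no α-hydrogen is left for loss of benzyl alcohol.

**Step 3**
Reactants: 4 4-(benzyloxy)-3-chloro-3-methylbutan-2-one; 5 3-methylfuran
Product: 7 (1S,2R,5S)-2-[(benzyloxy)methyl]-2,6-dimethyl-8-oxabicyclo[3.2.1]oct-6-en-3-one (racemic; needed enantiomer drawn; C11 methyl axial and cis to the oxygen bridge), via oxyallyl cation 6 (not isolated)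
Conditions: NaOCH2CF3 (1.2 equiv), 5 (4 equiv), CF3CH2OH, 0 °C to rt
Reagents that add atoms: 3-methylfuran (5), Cc1ccoc1
Why: Trifluoroethoxide enolises 4 toward its methyl group (future C2) and the tertiary C11–Cl bond ionises in the polar, weakly nucleophilic solvent, giving the C11–C1–C2 2-oxyallyl cation 6. Cation 6 adds as the three-carbon component across C2 and C5 of 3-methylfuran, the closest known reaction type being the (4+3) cycloaddition of oxyallyl cations from α-halo ketones with furans under alkoxide/fluoroalcohol conditions. The seven-membered carbocycle closes by cycloaddition, forming C2–C3 and C6–C11 in one operation (concerted but asynchronous, or stepwise through the furan-derived oxocarbenium ion), and the furan oxygen remains as the C3–O–C6 bridge. The step needs the unsubstituted terminus C2 to bond to the furan carbon next to the methyl group, which is secured because that carbon is the most nucleophilic one (charge develops on the methyl-bearing carbon) and because this pairing keeps quaternary C11 away from the C4 methyl. C3 and C6 are set cis by suprafacial addition to the furan, and C11 is set relative to them by a compact transition state in which the larger, sodium-coordinating benzyloxymethyl group takes the outer position syn to the oxyallyl oxygen and ends equatorial, leaving the methyl axial and cis to the bridge. The adduct is racemic, minor regio- or C11-isomers are removed by chromatography, and excess furan is used to outrun Favorskii rearrangement and solvent capture.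

**Step 4**
Reactants: 7 oxabicyclic ketone
Product: 9 (6S,7R)-7-[(benzyloxy)methyl]-6-hydroxy-4,7-dimethylcyclohepta-2,4-dien-1-one (racemic; needed enantiomer drawn; ring C7 = C11; C6–OH β), via trimethylsilyl ether 8 (not isolated)
Conditions: Me3SiOSO2CF3 (2.5 equiv), Et3N (4 equiv), CH2Cl2, 0 °C to rt; then 0.5 M HCl, THF, 0 °C
Reagents that add atoms: trimethylsilyl trifluoromethanesulfonate, C[Si](C)(C)OS(=O)(=O)C(F)(F)F (silyl group of 8 only, lost again in 9)
Why: Silyl-triflate-promoted β-elimination (E1cB type): the ketone can enolise only toward C2, silylation of the bridge oxygen makes C3–O the leaving bond, quaternary C11 blocks dehydration to a tropone, and C6 and C11 are untouched.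

**Step 5**
Reactants: 9 racemic hydroxy dienone
Product: 10 (6S,7R)-7-[(benzyloxy)methyl]-6-hydroxy-4,7-dimethylcyclohepta-2,4-dien-1-one (single enantiomer)
Conditions: immobilised Burkholderia cepacia lipase, vinyl acetate, t-BuOMe, 35 °C, stopped just past half conversion
Reagents that add atoms: none
Why: Lipase-catalysed kinetic resolution by transesterification: with the quaternary C11 side as the large group and vinylic C5 as the medium group, the size rule predicts acylation of the (6R)-alcohol, so the needed (6S)-alcohol should stay unreacted and is separated from the ester by chromatography.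

**Step 6**
Reactants: 10 (6S,7R)-hydroxy dienone
Product: 11 (6S,7R)-7-[(benzyloxy)methyl]-6-[(tert-butyldimethylsilyl)oxy]-4,7-dimethylcyclohepta-2,4-dien-1-one
Conditions: tBuMe2SiOSO2CF3, 2,6-lutidine, CH2Cl2, −78 to 0 °C
Reagents that add atoms: tert-butyldimethylsilyl trifluoromethanesulfonate, CC(C)(C)[Si](C)(C)OS(=O)(=O)C(F)(F)F
Why: Silyl triflate silylation of a hindered secondary alcohol prevents re-closure of the bridge by oxa-Michael addition and turns the C6 oxygen into a bulky shield of the β face.

**Step 7**
Reactants: 11 silyloxy dienone; 12 2-(2-bromoethyl)-2-methyl-1,3-dioxolane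
Product: 13 (5R,6S,7R)-7-[(benzyloxy)methyl]-6-[(tert-butyldimethylsilyl)oxy]-4,7-dimethyl-5-[2-(2-methyl-1,3-dioxolan-2-yl)ethyl]cyclohept-3-en-1-one (side chain at C5 α, trans to C6–OSi)
Conditions: 12, Mg, THF, 25 °C; CuBr·SMe2 (0.5 equiv per Grignard), THF/Me2S, −78 °C; then 11, −78 to −30 °C
Reagents that add atoms: 2-(2-bromoethyl)-2-methyl-1,3-dioxolane (12), CC1(CCBr)OCCO1
Why: Organocuprate 1,6-conjugate addition to a 2,4-dienone transfers the C10–C7 chain to the δ-carbon C5 from the α face, anti to the neighbouring silyloxy group, and kinetic α-protonation of the dienolate leaves the C3=C4 β,γ-enone.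

**Step 8**
Reactants: 13 ketal
Product: 14 (5R,6S,7R)-7-[(benzyloxy)methyl]-6-[(tert-butyldimethylsilyl)oxy]-4,7-dimethyl-5-(3-oxobutyl)cyclohept-3-en-1-one
Conditions: pyridinium p-toluenesulfonate (cat.), acetone/H2O, 45 °C
Reagents that add atoms: water, O
Why: Mild acid-catalysed ketal hydrolysis frees the C8 methyl ketone while the hindered silyl ether and the benzyl ether survive, and any C2=C3 isomer formed converges in step 9.

**Step 9**
Reactants: 14 diketone
Product: 15 bis(enol silane) of 14: ring C1(OSiMe3)=C2–C3=C4 silyloxydiene, side chain CH2CH2C(OSiMe3)=CH2 (C5, C6 and C11 unchanged)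
Conditions: LiN(iPr)2 (2.5 equiv), Me3SiCl (4 equiv, present from the start), THF, −78 °C
Reagents that add atoms: chlorotrimethylsilane, C[Si](C)(C)Cl
Why: Kinetic deprotonation with in situ silyl trapping removes the doubly activated C2–H of the ring ketone (extended dienolate) and a proton of the methyl group C7 of the side-chain ketone (terminal enolate).

**Step 10**
Reactants: 15 bis(enol silane)
Product: 16 cis-fused bicyclo[5.4.0] enone–ketone: seven-membered ring C1(=O)–C2=C3–C4–C5–C6–C11 fused at C4–C5 to the cyclohexanone C4–C7–C8(=O)–C9–C10–C5; C4–Me β, C5–H β, C6–OSi β, C11–Me β, C11–CH2OBn α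
Conditions: (NH4)2Ce(NO3)6 (2.2 equiv), NaHCO3, MeCN, −30 to 0 °C
Reagents that add atoms: none
Why: Oxidative cross-coupling of enol silanes by one-electron oxidation: the electron-rich silyloxydiene gives a delocalised radical that the terminal enol silane carbon C7 captures at the γ-carbon C4 (six-membered ring; attack at C2 would need an eight-membered ring), the chain anchored on the α face of C5 should reach only the α face of C4 so that the fusion is cis with the C4 methyl β, and loss of the second electron and both silyl groups returns the C1 enone and the C8 ketone.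

**Step 11**
Reactants: 16 bicyclic enone–ketone
Product: 18 C3-hydroxy C1,C8-diketone (C3 epimers, other centres as in 16), via pinacol boronate 17 (not isolated)
Conditions: CuCl (10 mol %), Xantphos (10 mol %), NaOtBu (15 mol %), B2pin2 (1.3 equiv), MeOH (2 equiv), THF, rt; then NaBO3·4H2O, THF/H2O, rt
Reagents that add atoms: bis(pinacolato)diboron, CC1(C)OB(OC1(C)C)B1OC(C)(C)C(C)(C)O1; sodium perborate (oxygen atom), [Na+].[O-]OB=O
Why: Copper-catalysed conjugate borylation followed by C–B oxidation puts oxygen on C3 of the only enone present, and the C3 configuration does not matter because the carbinol is oxidised in step 12.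

**Step 12**
Reactants: 18 β-hydroxy ketone
Product: 19 C1,C3,C8-triketone (other centres as in 16)
Conditions: Dess–Martin periodinane, CH2Cl2, rt
Reagents that add atoms: none
Why: Dess–Martin oxidation converts the β-hydroxy ketone into the 1,3-diketone under neutral conditions that avoid retro-aldol cleavage and dehydration.

**Step 13**
Reactants: 19 triketone
Product: 20 C3 methoxymethyl enol ether: C1(=O)–C2H=C3(OCH2OMe), C8 ketone free (other centres as in 16)
Conditions: MeOCH2Cl, iPr2NEt, CH2Cl2, 0 °C
Reagents that add atoms: chloromethyl methyl ether, COCCl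
Why: O-alkylation of the enolisable 1,3-diketone by a hard oxocarbenium-type electrophile gives a vinylogous ester that has no acidic hydrogen (C4 and C11 are quaternary), is a poor Michael acceptor and should be inert to the bases and the cuprate that follow.

**Step 14**
Reactants: 20 silyl ether
Product: 21 C6 β-alcohol of 20
Conditions: Bu4NF, THF, rt to 45 °C
Reagents that add atoms: none
Why: Fluoride desilylation frees the C6 hydroxyl with its configuration unchanged, while the acetal-type enol ether and the benzyl ether are stable to fluoride.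

**Step 15**
Reactants: 21 C6 alcohol
Product: 22 C6 β-methanesulfonate of 21
Conditions: MeSO2Cl, Et3N, CH2Cl2, 0 °C
Reagents that add atoms: methanesulfonyl chloride, CS(=O)(=O)Cl
Why: Mesylation through sulfene works on hindered secondary alcohols and keeps the C–O bond, so the leaving group stands on the β face, opposite C7.

**Step 16**
Reactants: 22 keto mesylate
Product: 23 tricyclic ketone with the cyclobutane C4–C5–C6–C7 closed (bicyclo[3.1.1]heptan-2-one C5–C6–C7–C8(=O)–C9–C10 bridged by C4); C6–H β, C7–H as in the target, C3 enol ether and C11 substituents unchanged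
Conditions: KOtBu (1.3 equiv), t-BuOH/THF, rt to 50 °C
Reagents that add atoms: none
Why: Intramolecular enolate alkylation (4-exo-tet), the classical closure of bicyclo[3.1.1]heptan-2-ones from 4-(1-sulfonyloxyalkyl)cyclohexanones: under equilibrating conditions only the C7 enolate finds the C6–O bond aligned for backside attack in the rotamer that the seven-membered ring allows, it attacks from the α face with inversion at C6, C7 is fixed by the bridged geometry, and anti E2 loss of mesylate is not available because the only β-hydrogen (C5–H) is cis to it.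

**Step 17**
Reactants: 23 tricyclic ketone
Product: 24 tricyclic C8(=O)–C9=C10 enone (bicyclo[3.1.1]hept-3-en-2-one unit)
Conditions: LiN(iPr)2 (1.2 equiv), THF, −78 °C; then PhS(Cl)=NtBu, −78 °C
Reagents that add atoms: none
Why: One-pot sulfinimidoyl chloride dehydrogenation of a lithium enolate (Mukaiyama dehydrogenation) is regiospecific because the C8 ketone can enolise only toward C9, C7 being a bridgehead.

**Step 18**
Reactants: 24 tricyclic enone
Product: 25 (10R)-methyl ketone (C10–Me on the side of the C6–H bridge, anti to the C4 methyl)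
Conditions: Me2CuLi (from CuI and MeLi), Et2O, −78 to −20 °C
Reagents that add atoms: lithium dimethylcuprate, [Li+].C[Cu-]C
Why: Cuprate conjugate addition to a bicyclo[3.1.1]hept-3-en-2-one takes the face flanked by the C6–H bridge, because the methyl group of the C4 bridge overhangs the other face, and the vinylogous ester does not compete.

**Step 19**
Reactants: 25 enol ether
Product: 26 tricyclic C1,C3,C8-triketone benzyl ether
Conditions: 1 M HCl, THF, rt
Reagents that add atoms: none
Why: Acid hydrolysis of the methoxymethyl acetal unmasks the 1,3-diketone, and either enol ether regioisomer gives the same product.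

**Step 20**
Reactants: 26 benzyl ether
Product: 27 tricyclic triketone with free C11–CH2OH
Conditions: H2 (1 atm), Pd/C, EtOAc, rt
Reagents that add atoms: none
Why: Catalytic hydrogenolysis of the benzyl ether is placed here because no C=C bond is present and the neutral medium avoids retro-aldol loss of the hydroxymethyl group.

**Step 21**
Reactants: 27 hydroxymethyl triketone
Product: 29 triol ketone: C1–OH β, C3–OH α, C11–CH2OH, C8 ketone, via hydroxy diketone 28 (not isolated)
Conditions: Me4NBH(OAc)3 (excess), MeCN/AcOH, −30 to 0 °C
Reagents that add atoms: none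
Why: Hydroxyl-directed triacetoxyborohydride reduction (Evans–Saksena) run as a relay: the α-oriented C11–CH2OH binds boron and delivers hydride to the α face of the C1 ketone (C1–OH β, 28), the new β-hydroxyl then delivers hydride to the β face of the C3 ketone (C3–OH α, trans-1,3-diol), and the C8 ketone, which has no β-hydroxyl partner, should not be reduced by this mild reagent.

**Step 22**
Reactants: 29 triol
Product: 30 primary tert-butyldimethylsilyl ether, C1 and C3 hydroxyls free
Conditions: tBuMe2SiCl (1.05 equiv), imidazole, CH2Cl2/DMF, 0 °C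
Reagents that add atoms: tert-butyldimethylsilyl chloride, CC(C)(C)[Si](C)(C)Cl
Why: Steric selection in silylation takes the primary hydroxyl ahead of the two secondary hydroxyls, each of which adjoins a quaternary carbon.

**Step 23**
Reactants: 30 diol; 31 angelic acid, (Z)-2-methylbut-2-enoic acid
Product: 32 C1,C3-bis[(Z)-2-methylbut-2-enoate] silyl ether
Conditions: 31 (6 equiv), 2,4,6-Cl3C6H2COCl (6 equiv), Et3N, toluene, rt; then 30, 80 °C
Reagents that add atoms: angelic acid (31), C/C=C(/C)C(=O)O
Why: Yamaguchi-type mixed anhydride acylation without a nucleophilic catalyst acylates hindered secondary alcohols while avoiding the addition–elimination pathway that turns angelates into tiglates.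

**Step 24**
Reactants: 32 silyl ether
Product: 33 target, CNP0287707.1
Conditions: HF·pyridine, THF, 0 °C to rt
Reagents that add atoms: none
Why: Fluoride desilylation in a mildly acidic, non-nucleophilic medium leaves the (Z)-esters unisomerised and avoids base-induced acyl migration from C1–O to the freed primary hydroxyl.

**Compound list**
1 | 4-hydroxy-3-methylbutan-2-one (racemic) | CC(=O)C(C)CO | starting material
2 | benzyl 2,2,2-trichloroacetimidate | N=C(OCc1ccccc1)C(Cl)(Cl)Cl | starting material
3 | 4-(benzyloxy)-3-methylbutan-2-one (racemic) | CC(=O)C(C)COCc1ccccc1 | intermediate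
4 | 4-(benzyloxy)-3-chloro-3-methylbutan-2-one (racemic) | CC(=O)C(C)(Cl)COCc1ccccc1 | intermediate
5 | 3-methylfuran | Cc1ccoc1 | starting material
6 | 1-(benzyloxymethyl)-1-methyl-2-oxidoallyl cation (not isolated) | C=C([O-])[C+](C)COCc1ccccc1 | intermediate
7 | (1S,2R,5S)-2-[(benzyloxy)methyl]-2,6-dimethyl-8-oxabicyclo[3.2.1]oct-6-en-3-one (racemate, needed enantiomer drawn) | O=C1C[C@@H]2O[C@@H](C=C2C)[C@@]1(C)COCc1ccccc1 | intermediate
8 | trimethylsilyl ether of 9 (racemate, not isolated) | O=C1C=CC(C)=C[C@H](O[Si](C)(C)C)[C@@]1(C)COCc1ccccc1 | intermediate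
9 | 7-[(benzyloxy)methyl]-6-hydroxy-4,7-dimethylcyclohepta-2,4-dien-1-one, OH cis to the ring methyl at C7 (racemate, needed enantiomer drawn) | O=C1C=CC(C)=C[C@H](O)[C@@]1(C)COCc1ccccc1 | intermediate
10 | (6S,7R)-7-[(benzyloxy)methyl]-6-hydroxy-4,7-dimethylcyclohepta-2,4-dien-1-one (single enantiomer) | O=C1C=CC(C)=C[C@H](O)[C@@]1(C)COCc1ccccc1 | intermediate
11 | (6S,7R)-7-[(benzyloxy)methyl]-6-[(tert-butyldimethylsilyl)oxy]-4,7-dimethylcyclohepta-2,4-dien-1-one | O=C1C=CC(C)=C[C@H](O[Si](C)(C)C(C)(C)C)[C@@]1(C)COCc1ccccc1 | intermediate
12 | 2-(2-bromoethyl)-2-methyl-1,3-dioxolane | CC1(CCBr)OCCO1 | starting material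
13 | (5R,6S,7R)-7-[(benzyloxy)methyl]-6-[(tert-butyldimethylsilyl)oxy]-4,7-dimethyl-5-[2-(2-methyl-1,3-dioxolan-2-yl)ethyl]cyclohept-3-en-1-one | O=C1CC=C(C)[C@@H](CCC2(C)OCCO2)[C@H](O[Si](C)(C)C(C)(C)C)[C@@]1(C)COCc1ccccc1 | intermediate
14 | (5R,6S,7R)-7-[(benzyloxy)methyl]-6-[(tert-butyldimethylsilyl)oxy]-4,7-dimethyl-5-(3-oxobutyl)cyclohept-3-en-1-one | O=C1CC=C(C)[C@@H](CCC(C)=O)[C@H](O[Si](C)(C)C(C)(C)C)[C@@]1(C)COCc1ccccc1 | intermediate
15 | bis(trimethylsilyl enol ether) of 14 (ring silyloxydiene, terminal side-chain enol silane) | C[Si](C)(C)OC1=CC=C(C)[C@@H](CCC(=C)O[Si](C)(C)C)[C@H](O[Si](C)(C)C(C)(C)C)[C@@]1(C)COCc1ccccc1 | intermediate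
16 | cis-fused bicyclic C1 enone / C8 ketone (C4–Me β, C5–H β, C6–OSi β) | O=C1C=C[C@@]2(C)CC(=O)CC[C@H]2[C@H](O[Si](C)(C)C(C)(C)C)[C@@]1(C)COCc1ccccc1 | intermediate
17 | C3 pinacol boronate of the C1,C8-diketone (C3 epimers, not isolated) | O=C1CC(B3OC(C)(C)C(C)(C)O3)[C@@]2(C)CC(=O)CC[C@H]2[C@H](O[Si](C)(C)C(C)(C)C)[C@@]1(C)COCc1ccccc1 | intermediate
18 | C3-hydroxy C1,C8-diketone (C3 epimers) | O=C1CC(O)[C@@]2(C)CC(=O)CC[C@H]2[C@H](O[Si](C)(C)C(C)(C)C)[C@@]1(C)COCc1ccccc1 | intermediate
19 | bicyclic C1,C3,C8-triketone | O=C1CC(=O)[C@@]2(C)CC(=O)CC[C@H]2[C@H](O[Si](C)(C)C(C)(C)C)[C@@]1(C)COCc1ccccc1 | intermediate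
20 | C3 methoxymethyl enol ether of 19 | O=C1C=C(OCOC)[C@@]2(C)CC(=O)CC[C@H]2[C@H](O[Si](C)(C)C(C)(C)C)[C@@]1(C)COCc1ccccc1 | intermediate
21 | C6 β-alcohol | O=C1C=C(OCOC)[C@@]2(C)CC(=O)CC[C@H]2[C@H](O)[C@@]1(C)COCc1ccccc1 | intermediate
22 | C6 β-methanesulfonate | O=C1C=C(OCOC)[C@@]2(C)CC(=O)CC[C@H]2[C@H](OS(C)(=O)=O)[C@@]1(C)COCc1ccccc1 | intermediate
23 | tricyclic C8 ketone (cyclobutane closed) | O=C1C=C(OCOC)[C@]2(C)[C@@H]3[C@@H]([C@H]2C(=O)CC3)[C@@]1(C)COCc1ccccc1 | intermediate
24 | tricyclic C8 enone (C9=C10) | O=C1C=C(OCOC)[C@]2(C)[C@@H]3[C@@H]([C@H]2C(=O)C=C3)[C@@]1(C)COCc1ccccc1 | intermediate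
25 | tricyclic (10R)-methyl C8 ketone | O=C1C=C(OCOC)[C@]2(C)[C@@H]3[C@@H]([C@H]2C(=O)C[C@H]3C)[C@@]1(C)COCc1ccccc1 | intermediate
26 | tricyclic C1,C3,C8-triketone benzyl ether | O=C1CC(=O)[C@]2(C)[C@@H]3[C@@H]([C@H]2C(=O)C[C@H]3C)[C@@]1(C)COCc1ccccc1 | intermediate
27 | tricyclic C1,C3,C8-triketone with C11–CH2OH | O=C1CC(=O)[C@]2(C)[C@@H]3[C@@H]([C@H]2C(=O)C[C@H]3C)[C@@]1(C)CO | intermediate
28 | C1 β-hydroxy C3,C8-diketone (not isolated) | O[C@@H]1CC(=O)[C@]2(C)[C@@H]3[C@@H]([C@H]2C(=O)C[C@H]3C)[C@@]1(C)CO | intermediate
29 | triol ketone (C1–OH β, C3–OH α) | O[C@@H]1C[C@@H](O)[C@]2(C)[C@@H]3[C@@H]([C@H]2C(=O)C[C@H]3C)[C@@]1(C)CO | intermediate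
30 | primary tert-butyldimethylsilyl ether of 29 | O[C@@H]1C[C@@H](O)[C@]2(C)[C@@H]3[C@@H]([C@H]2C(=O)C[C@H]3C)[C@@]1(C)CO[Si](C)(C)C(C)(C)C | intermediate
31 | angelic acid, (Z)-2-methylbut-2-enoic acid | C/C=C(/C)C(=O)O | starting material
32 | C1,C3-diangelate silyl ether | C/C=C(/C)C(=O)O[C@@H]1C[C@@H](OC(=O)/C(C)=C\C)[C@]2(C)[C@@H]3[C@@H]([C@H]2C(=O)C[C@H]3C)[C@@]1(C)CO[Si](C)(C)C(C)(C)C | intermediate
33 | CNP0287707.1, (1R,3R,4R,5S,6S,7R,10R,11S) in the numbering used here | C/C=C(/C)C(=O)O[C@@H]1C[C@@H](OC(=O)/C(C)=C\C)[C@]2(C)[C@@H]3[C@@H]([C@H]2C(=O)C[C@H]3C)[C@@]1(C)CO | target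

Total step count: 24. Longest linear sequence: 24 steps (from 1).

**Steps most likely to fail**

Step 3 (key step).
- What may go wrong: capture of the cation by the solvent, Favorskii rearrangement of the chloro enolate, or erosion of regio- and C11-facial selectivity if the addition turns fully stepwise.
- Fallback: the same ring-forming disconnection, with the three-carbon unit made by reduction instead of base-induced ionisation. It sets out from 3.
- Acid-catalysed double bromination (Br2, catalytic HBr, CH2Cl2) should give 4-(benzyloxy)-1,3-dibromo-3-methylbutan-2-one F1.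
- F1 is then reduced with zinc–copper couple in THF at −10 °C in the presence of 5.
- The zinc-bound oxyallyl species forms under non-basic, non-nucleophilic conditions, so there is no Favorskii pathway and no solvent capture. It is less electrophilic, which favours the compact concerted mode. The route is rejoined at 7.

Step 10.
- What may go wrong: oxidation of the enol silanes without C–C bond formation (hydrolysis back to the diketone, trapping by nitrate, intermolecular coupling), or ring closure to the trans fusion.
- Fallback: the oxidative closure is replaced by an intramolecular dienolate alkylation. It sets out from 11.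
- The homocuprate from 3-methylbut-3-enylmagnesium bromide (from commercial 4-bromo-2-methylbut-1-ene) is added 1,6 as in step 7. The crude product is conjugated with DBU to the 5-(3-methylbut-3-enyl)cyclohept-2-enone F2 (C4 epimers).
- Ene-type allylic chlorination of the only electron-rich alkene (Ca(OCl)2, solid CO2, CH2Cl2/H2O) should give the 2-(chloromethyl)allyl compound F3.
- KOtBu in THF forms the extended dienolate by γ-deprotonation at C4. This is alkylated at C4 (6-exo-tet; attack at C2 would need an eight-membered ring) to give the 8-methylene bicycle F4.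
- Ozonolysis of the 1,1-disubstituted alkene in the presence of the electron-poor enone (O3, CH2Cl2/pyridine, −78 °C; Me2S) returns to 16.

Step 7.
- What may go wrong: competing 1,4-transfer to C3, slow transfer to the hindered C5, or poor facial selectivity.
- Fallback: a change from organocopper to radical chemistry. It sets out from 11.
- Photoredox decarboxylative Giese-type addition is run with 4-oxopentanoic acid, Ir[dF(CF3)ppy]2(dtbbpy)PF6 (1 mol %) and K2HPO4 in DMF under blue light.
- This generates the primary 3-oxobutyl radical, which should add to the diene terminus C5 because this gives the most delocalised radical, again anti to the silyloxy group.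
- Reduction and protonation give 14 directly, so steps 7 and 8 are both replaced. This fallback makes no compound outside the list (F0).

**Further compounds**
F1 | step 3 | 4-(benzyloxy)-1,3-dibromo-3-methylbutan-2-one (racemic) | O=C(CBr)C(C)(Br)COCc1ccccc1
F2 | step 10 | 7-[(benzyloxy)methyl]-6-[(tert-butyldimethylsilyl)oxy]-4,7-dimethyl-5-(3-methylbut-3-enyl)cyclohept-2-en-1-one (C4 epimers) | O=C1C=CC(C)[C@@H](CCC(C)=C)[C@H](O[Si](C)(C)C(C)(C)C)[C@@]1(C)COCc1ccccc1
F3 | step 10 | 5-[3-(chloromethyl)but-3-enyl] analogue of F2 (C4 epimers) | O=C1C=CC(C)[C@@H](CCC(=C)CCl)[C@H](O[Si](C)(C)C(C)(C)C)[C@@]1(C)COCc1ccccc1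
F4 | step 10 | cis-fused bicyclic C1 enone with exocyclic methylene at C8 | O=C1C=C[C@@]2(C)CC(=C)CC[C@H]2[C@H](O[Si](C)(C)C(C)(C)C)[C@@]1(C)COCc1ccccc1
F0 | step 7 | none | none
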